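(The numbers in the tables are calculated on assumed constants, and the scatter is random.)

| flask | Q | D | X | remark | time |
|---|---|---|---|---|---|
| alder | 0.47 M | 0.705 M | 0.47 M | run made earlier |  |
| birch | 0.47 M | 0.35 M | 0.47 M | run made earlier |  |
| green | 0.47 M | 0.705 M | 0.470 M | a closed flask charged with all of it at once and left for 20 h | 20 h |
| teal | 0.47 M (fed, over 10.0 h) | 0.705 M | 0.470 M | all but Q at the start; Q goes in evenly over 10.0 h, the run ends at 20 h | 20 h |
| blue | 0.47 M | 0.705 M | 0.470 M | one stirred flow tank at steady state, fed with the mixture as stated, mean residence time 20 h |  |
| grey | 0.47 M | 0.705 M (fed, over 10.0 h) | 0.470 M | all but D at the start; D goes in evenly over 10.0 h, the run ends at 20 h | 20 h |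

| alder: time / h | alder: L / % | birch: time / h | birch: L / % |
|---|---|---|---|
| 1.50 | 46 | 0.833 | 27 |
| 3.00 | 56 | 1.50 | 37 |
| 5.00 | 66 | 2.50 | 34 |
| 6.00 | 67 | 3.00 | 37 |
| 8.00 | 67 | 4.00 | 43 |
| 10.0 | 69 | 5.00 | 46 |
| 12.0 | 72 | 6.00 | 46 |

(standard deviation of a reading: 2 percentage points)

- the stated concentrations are those of everything mixed, before any reaction; amounts are the same in each set-up
- the feed brings no volume worth counting
- the earlier runs were made in a closed, stirred flask

- the set-up with the highest amount of L at the outlet or at the end, in percent of the Q put in ("none" if the first two lie within 2 percentage points) (green / teal / blue / grey / none)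
- amount of L at the outlet or at the end, in percent of the Q put in, green
- amount of L at the outlet or at the end, in percent of the Q put in, teal
- amount of L at the outlet or at the end, in percent of the Q put in, blue
- amount of L at the outlet or at the end, in percent of the Q put in, grey

1. The alder run keeps a leftover. From 5.00 h to 8.00 h L stands on a shelf at about 66.7% of the Q charged, so about 33.3% of Q has not become L.

2. The birch run, with [D] = 0.35 M in place of 0.705 M, has its shelf at about 36.0% from 1.50 h to 3.00 h, lower than alder's.

3. So we set two amounts side by side: the L on this shelf and the D charged. Alder gives 0.444 and birch 0.483. Their mean, 0.464, is our shelf ratio, the L on the shelf per D charged. The two ratios lie close, so in these two runs the shelf rises nearly in step with the D charged.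

4. Our reckoning: each set-up holds [D] = 0.705 M for [Q] = 0.47 M, so the shelf lies near 69.6% of the Q charged. Alder still crept from 67% to 72% by 12.0 h, so we put green, teal and grey just above the shelf and about level. Blue must deliver 0.0348 /h of the Q charged at the shelf, more than alder's late pace of 0.00833 /h, so we put blue below the shelf.

5. The forecast differs. It names teal as best, with green 73%, teal 82%, blue 76% and grey 45%, and it says of grey: “Q sits without base and dimerises”.

6. The flasks give green 75.9%, teal 71.9%, blue 60.6% and grey 72.6%, so green is best.

    Q + E → J + L (k = 0.00190 /M/s)
    E + J ⇌ X, settled at all times (K = 720 /M)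
    J + D ⇌ Z, settled at all times (K = 190 /M)
    E ⇌ G (K = 0.460, k = 1.80 × 10⁻⁵ /s)

Green ends at 0.506 L per D charged and grey at 0.484, both a little above the shelf ratio of 0.464, though grey received its D over 10.0 h. Each L made releases one J, and J can take E back into X. The parking of J + D as Z is the main reason for green's yield: with that parking struck out, green ends at 32.9% in place of 75.9%.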